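**Plan**

1. Cuts (core numbering: bicyclo[3.2.1]octenone C1 quaternary bridgehead, C2 ketone, C3=C4, C5 bridgehead CH, C6 methylidene carbon, C7 acetoxy carbon, C8 bridge CH2): (a) C1–C2 of the enone ring by a retro-Cope shift that reconnects C4–C6 as a cyclopropane; (b) the CH2–CH(O) bond between the C1 side chain and the lactone (radical conjugate addition); (c) the lactone C–O bond, the ring-fusion C–C bond to the lactone carbinol carbon and the quaternary methyl of the cyclohexane part.
2. Enabling feature: the three-carbon bridge C2–C3=C4 and the two-carbon bridge C6–C7(O), taken at the enol level C6=C7(O), are the two allyl halves of a 1,5-diene joined at C1–C2. The cyclopentane ring C1–C7–C6–C5–C8 is present throughout, so the precursor is a 2-silyloxy-6-endo-vinylbicyclo[3.1.0]hex-2-ene (cyclopropane C4–C5–C6).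
3. Forward order: cyclohexane (from 1) → lactone ring → separately cyclopentene → cyclopropane-fused cyclopentane (temporary lactone tether) → fragment union → last, the six-membered enone ring C1–C2–C3–C4–C5–C8 by the strain-releasing [3,3] shift → adjustment of C6/C7 and C2.
4. Stereochemistry: the lactone quaternary carbon comes from ligand-controlled conjugate methylation; the ring fusion, the tertiary carbinol and the lactone carbinol come from the convex face of the cis-fused lactone; C5 and C1 come from a CBS-set carbinol relayed through a tethered cyclopropanation and the Cope shift; C7 comes from exo-face hydride delivery.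

Key step: step 14

Remark: the configuration at the carboxyl-bearing carbon of 4–8, at the ketone α-carbon of 22 and at the benzyloxy-bearing carbon formed in step 14 is immaterial, because each of these centres becomes trigonal later.

Step 1
Reactants: 1 methyl 3-oxocyclohex-1-ene-1-carboxylate; 2 benzyl glyoxylate
Product: 5 benzyl (3aS,7aR)-7a-methyl-1,4-dioxooctahydroisobenzofuran-3-carboxylate (cis-fused keto lactone; epimers at C3), via zinc enolate 3 (not isolated), via zinc aldolate 4 (not isolated)
Conditions: Me2Zn, Cu(OTf)2 (5 mol%), chiral sulfonate-bearing imidazolinium salt (carbene precursor, 6 mol%), Et2O, −30 °C; then 2, −78 °C → rt; aq NH4Cl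
Reagents that add atoms: dimethylzinc, C[Zn]C
Why: Copper-catalysed asymmetric conjugate addition to the β-carboalkoxy enone should set the quaternary centre (R) under ligand control, the regiodefined zinc enolate is trapped by the glyoxylate in an aldol addition, and only the aldolate whose side chain is cis to the methyl ester can lactonise, so the ring-fusion centre is corrected by reversible aldol/enolisation.

Step 2
Reactants: 5 cis-fused keto lactone
Product: 6 benzyl (7aR)-7a-methyl-4-methylidene-1-oxooctahydroisobenzofuran-3-carboxylate (cis-fused; epimers at C3)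
Conditions: Zn, CH2Br2, TiCl4, THF/CH2Cl2, 0 °C → rt
Reagents that add atoms: dibromomethane, BrCBr
Why: Takai–Lombardo methylenation is non-basic and selective for ketones over esters and lactones, so the β-acyloxy ketone should neither eliminate nor epimerise.

Step 3
Reactants: 6 methylidene lactone
Product: 7 benzyl (3aS,4R,7aR)-4-hydroxy-4,7a-dimethyl-1-oxooctahydroisobenzofuran-3-carboxylate (epimers at C3)
Conditions: Co(acac)2 (20 mol%), PhSiH3, O2 (1 atm), THF/i-PrOH, rt
Reagents that add atoms: dioxygen, O=O
Why: Mukaiyama hydration (hydrogen-atom transfer to the 1,1-disubstituted alkene, O2 trapping of the tertiary radical, reduction of the peroxide) gives the Markovnikov tertiary alcohol, and O2 should approach the convex face of the cis-fused bicycle, anti to the neighbouring lactone C–C bond, placing the hydroxyl trans to the lactone (R).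

Step 4
Reactants: 7 hydroxy lactone benzyl ester
Product: 8 (3aS,4R,7aR)-4-hydroxy-4,7a-dimethyl-1-oxooctahydroisobenzofuran-3-carboxylic acid (epimers at C3)
Conditions: H2 (1 atm), Pd/C, EtOAc, rt
Reagents that add atoms: none
Why: Hydrogenolysis of the benzyl ester frees the α-acyloxy carboxylic acid needed as radical precursor without touching the lactone or the tertiary alcohol.

Step 5
Reactants: 9 2-methylcyclopent-2-en-1-one
Product: 10 (S)-2-methylcyclopent-2-en-1-ol
Conditions: (R)-2-methyl-CBS-oxazaborolidine (10 mol%), BH3·SMe2, THF, −20 °C; MeOH quench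
Reagents that add atoms: none
Why: Corey–Bakshi–Shibata reduction of a 2-substituted cyclopentenone, with the substituted alkenyl carbon as the large group, should give the S carbinol that fixes the absolute configuration of the whole bicyclic core.

Step 6
Reactants: 10 (S)-2-methylcyclopent-2-en-1-ol
Product: 12 (S)-2-methylcyclopent-2-en-1-yl diazoacetate, via tosylhydrazone ester 11 (not isolated)
Conditions: glyoxylic acid chloride p-toluenesulfonylhydrazone, PhNMe2, CH2Cl2, 0 °C; then Et3N, 0 °C → rt
Reagents that add atoms: glyoxylic acid chloride p-toluenesulfonylhydrazone, Cc1ccc(cc1)S(=O)(=O)NN=CC(Cl)=O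
Why: Acylation of the allylic alcohol followed by base-induced loss of sulfinate (Bamford–Stevens-type diazo formation) is the standard one-flask route to diazoacetates and leaves the carbinol centre untouched.

Step 7
Reactants: 12 (S)-2-methylcyclopent-2-en-1-yl diazoacetate
Product: 13 8-methyl-4-oxatricyclo[3.2.1.0(2,8)]octan-3-one (cyclopropane and lactone oxygen on the same face of the cyclopentane)
Conditions: Rh2(OAc)4 (1 mol%), CH2Cl2, 40 °C, slow addition
Reagents that add atoms: none
Why: Intramolecular cyclopropanation by the rhodium carbenoid is forced by the two-atom ester tether onto the alkene face that carries the carbinol oxygen, giving the all-cis tricyclic lactone with the future vinyl carbon endo.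

Step 8
Reactants: 13 tricyclic lactone
Product: 14 8-methyl-4-oxatricyclo[3.2.1.0(2,8)]octan-3-ol (lactol; anomers)
Conditions: i-Bu2AlH, CH2Cl2, −78 °C; Rochelle salt
Reagents that add atoms: none
Why: Half-reduction of the γ-lactone at low temperature stops at the lactol, a masked cis-hydroxy aldehyde that cannot epimerise at the cyclopropane carbon.

Step 9
Reactants: 14 lactol
Product: 15 1-methyl-6-endo-[(E)-2-(4,4,5,5-tetramethyl-1,3,2-dioxaborolan-2-yl)ethenyl]bicyclo[3.1.0]hexan-2-ol (hydroxyl cis to the cyclopropane)
Conditions: CrCl2, LiI, Cl2CHBpin, THF, rt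
Reagents that add atoms: 2-(dichloromethyl)-4,4,5,5-tetramethyl-1,3,2-dioxaborolane, ClC(Cl)B1OC(C)(C)C(C)(C)O1
Why: Takai–Utimoto olefination of the open aldehyde tautomer is non-basic and E-selective, so the alkenylboronate should form without epimerising the cis-cyclopropane.

Step 10
Reactants: 15 alkenylboronate alcohol
Product: 16 1-methyl-6-endo-[(E)-2-(4,4,5,5-tetramethyl-1,3,2-dioxaborolan-2-yl)ethenyl]bicyclo[3.1.0]hexan-2-one
Conditions: Dess–Martin periodinane (DMP), NaHCO3, CH2Cl2, 0 °C → rt
Reagents that add atoms: none
Why: Dess–Martin oxidation converts the cyclopropyl carbinol into the ketone under buffered, non-enolising conditions to which the alkenylboronate is inert.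

Step 11
Reactants: 16 alkenylboronate ketone
Product: 17 6-endo-[(E)-2-(4-methoxybenzyloxy)ethenyl]-1-methylbicyclo[3.1.0]hexan-2-one
Conditions: Cu(OAc)2, Et3N, 4-methoxybenzyl alcohol (excess), 4 Å MS, CH2Cl2, air, rt
Reagents that add atoms: 4-methoxybenzyl alcohol, COc1ccc(CO)cc1
Why: Chan–Lam-type copper-mediated etherification of alkenyl pinacol boronates with alcohols proceeds with retention of alkene geometry, giving the E enol ether whose oxygen becomes the enone oxygen.

Step 12
Reactants: 17 enol ether ketone
Product: 21 6-endo-[(E)-2-(4-methoxybenzyloxy)ethenyl]-1-methyl-3-methylidenebicyclo[3.1.0]hexan-2-one, via lithium enolate 18 (not isolated), via Mannich base 19 (not isolated), via ammonium iodide 20 (not isolated)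
Conditions: LiN(SiMe3)2, THF, −78 °C; N,N-dimethylmethyleneiminium iodide, −78 → 0 °C; MeI, rt; aq NaHCO3, CH2Cl2, rt; used at once
Reagents that add atoms: N,N-dimethylmethyleneiminium iodide, C=[N+](C)C.[I-]
Why: Mannich reaction of the only possible enolate (the other α-carbon is the quaternary cyclopropane carbon), N-methylation and Hofmann-type elimination give the exo-methylene ketone without acid that would hydrolyse the enol ether, and the enolate is kept at −78 °C so that it is trapped before it can rearrange.

Step 13
Reactants: 8 lactone carboxylic acid; 21 exo-methylene ketone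
Product: 22 3-{[(3R,3aS,4R,7aR)-4-hydroxy-4,7a-dimethyl-1-oxooctahydroisobenzofuran-3-yl]methyl}-6-endo-[(E)-2-(4-methoxybenzyloxy)ethenyl]-1-methylbicyclo[3.1.0]hexan-2-one (epimers at C3 of the bicyclohexanone)
Conditions: Ir[dF(CF3)ppy]2(dtbbpy)PF6 (1 mol%), K2HPO4, DMF, blue LEDs, rt
Reagents that add atoms: none
Why: In this photoredox decarboxylative Giese addition the carboxylate is oxidised and loses CO2 to give a nucleophilic α-acyloxy radical, which should add to the methylene terminus of the enone from the convex face of the cis-fused lactone (anti to the ring-fusion C–C bond) and so set the lactone carbinol centre (R).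

Step 14
Reactants: 22 union ketone
Product: 24 5-{[(3R,3aS,4R,7aR)-4,7a-dimethyl-1-oxo-4-(trimethylsilyloxy)octahydroisobenzofuran-3-yl]methyl}-4-(4-methoxybenzyloxy)-7-methyl-6-(trimethylsilyloxy)bicyclo[3.2.1]octa-2,6-diene, via silyl enol ether 23 (not isolated)
Conditions: Me3SiOTf, Et3N, CH2Cl2, −78 → 0 °C; then solvent change to toluene, 100 °C
Reagents that add atoms: trimethylsilyl trifluoromethanesulfonate, C[Si](C)(C)OS(=O)(=O)C(F)(F)F
Why: Soft enolisation (only the CH bearing the side chain can enolise) gives silyl enol ether 23, a cis-1,2-divinylcyclopropane in which the ring enol ether and the endo E-alkoxyvinyl group lie face to face; on heating it should undergo a concerted [3,3]-sigmatropic (Cope) shift through the boat transition state imposed by the fused ring, breaking the cyclopropane bond between the methyl-bearing and the vinyl-bearing carbon while the terminal vinyl carbon bonds to the enol ether β-carbon. The closest known reaction type is the thermal rearrangement of 2-silyloxy-6-endo-vinylbicyclo[3.1.0]hex-2-enes to bicyclo[3.2.1]octa-2,6-dienes carrying a silyl enol ether in the two-carbon bridge. The six-membered carbocycle is closed by this suprafacial C–C bond formation across the 1,3-positions of the existing cyclopentene (equivalently, the three-membered ring is enlarged to the seven-membered ring of the bridged bicycle), driven by release of cyclopropane strain. The quaternary bridgehead is set by chirality transfer, since the vinyl terminus can only reach the enol ether carbon on the face that carries the cyclopropane, so its configuration follows from the cyclopropane face fixed in step 7 and ultimately from the carbinol of step 5; the ether-bearing carbon formed from the E enol ether is oxidised later. The step needs the endo relation of vinyl group and ring alkene, E geometry at the vinyl terminus and enolisation toward the side-chain carbon, which are secured by the lactone tether of step 7 together with the non-basic olefination of step 9, by the geometry-retaining steps 9 and 11, and by the absence of any other enolisable position, while the competing homodienyl hydrogen shift of cis-alkylvinylcyclopropanes has a clearly higher barrier.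

Step 15
Reactants: 24 bicyclic silyl enol ether
Product: 25 1-{[(3R,3aS,4R,7aR)-4,7a-dimethyl-1-oxo-4-(trimethylsilyloxy)octahydroisobenzofuran-3-yl]methyl}-2-(4-methoxybenzyloxy)-6-methylidenebicyclo[3.2.1]oct-3-en-7-one
Conditions: Pd(OAc)2 (1.2 equiv), MeCN, rt
Reagents that add atoms: none
Why: In this Saegusa–Ito oxidation the palladium enolate at the methyl-bearing carbon can undergo β-hydride elimination only toward the methyl group, because the other β-hydrogen is at the bridgehead, so the exo-methylene enone should form regiospecifically.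

Step 16
Reactants: 25 exo-methylene enone
Product: 27 (7R)-7-hydroxy bicyclic diol (endo carbinol; tertiary alcohol free), via silyl ether carbinol 26 (not isolated)
Conditions: NaBH4, CeCl3·7H2O, MeOH, −78 → 0 °C; then pyridinium p-toluenesulfonate (cat.), MeOH, rt
Reagents that add atoms: none
Why: Luche reduction gives 1,2-reduction of the exocyclic enone with hydride delivered to the exo face (the side of the one-carbon bridge), the endo face being screened by the three-carbon bridge and its benzyloxy group, so the hydroxyl is formed endo (R), and mild acidic methanolysis then removes the tertiary trimethylsilyl ether.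

Step 17
Reactants: 27 diol
Product: 28 (7R)-7-acetoxy-2-(4-methoxybenzyloxy) bicyclic ester (tertiary alcohol free)
Conditions: Ac2O, pyridine, 4-dimethylaminopyridine (cat.), CH2Cl2, 0 °C → rt
Reagents that add atoms: acetic anhydride, CC(=O)OC(C)=O
Why: Acylation esterifies the secondary allylic alcohol while the tertiary alcohol should not react under these conditions.

Step 18
Reactants: 28 acetate
Product: 29 (7R)-7-acetoxy-2-hydroxy allylic alcohol
Conditions: DDQ, CH2Cl2/pH 7 buffer, 0 °C
Reagents that add atoms: none
Why: Oxidative cleavage of the 4-methoxybenzyl ether with DDQ frees the allylic alcohol under neutral conditions that should avoid acetyl migration and leave alkenes, acetate and lactone intact.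

Step 19
Reactants: 29 allylic alcohol
Product: 30 target, (1R,5S,7R)-1-{[(3R,3aS,4R,7aR)-4-hydroxy-4,7a-dimethyl-1-oxooctahydroisobenzofuran-3-yl]methyl}-6-methylidene-2-oxobicyclo[3.2.1]oct-3-en-7-yl acetate
Conditions: DMP, NaHCO3, CH2Cl2, 0 °C → rt
Reagents that add atoms: none
Why: Dess–Martin oxidation of the allylic alcohol gives the conjugated enone, and no centre is at risk because the α-carbon is the quaternary bridgehead and the β-acetoxy group has no α-hydrogen through which to eliminate.

**Compound list**

1 | methyl 3-oxocyclohex-1-ene-1-carboxylate | COC(=O)C1=CC(=O)CCC1 | starting material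
2 | benzyl glyoxylate | O=CC(=O)OCc1ccccc1 | starting material
3 | methylzinc enolate of methyl (R)-1-methyl-3-oxocyclohexane-1-carboxylate | COC(=O)[C@]1(C)CCCC(O[Zn]C)=C1 | intermediate
4 | zinc aldolate, benzyl 2-[(2R)-2-(methoxycarbonyl)-2-methyl-6-oxocyclohexyl]-2-(methylzinciooxy)acetate | COC(=O)[C@]1(C)CCCC(=O)C1C(O[Zn]C)C(=O)OCc1ccccc1 | intermediate
5 | benzyl (3aS,7aR)-7a-methyl-1,4-dioxooctahydroisobenzofuran-3-carboxylate, cis-fused | O=C(OCc1ccccc1)C1OC(=O)[C@]2(C)CCCC(=O)[C@H]12 | intermediate
6 | benzyl (7aR)-7a-methyl-4-methylidene-1-oxooctahydroisobenzofuran-3-carboxylate, cis-fused | O=C(OCc1ccccc1)C1OC(=O)[C@]2(C)CCCC(=C)[C@H]12 | intermediate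
7 | benzyl (3aS,4R,7aR)-4-hydroxy-4,7a-dimethyl-1-oxooctahydroisobenzofuran-3-carboxylate | O=C(OCc1ccccc1)C1OC(=O)[C@]2(C)CCC[C@@](C)(O)[C@H]12 | intermediate
8 | (3aS,4R,7aR)-4-hydroxy-4,7a-dimethyl-1-oxooctahydroisobenzofuran-3-carboxylic acid | OC(=O)C1OC(=O)[C@]2(C)CCC[C@@](C)(O)[C@H]12 | intermediate
9 | 2-methylcyclopent-2-en-1-one | CC1=CCCC1=O | starting material
10 | (S)-2-methylcyclopent-2-en-1-ol | CC1=CCC[C@@H]1O | intermediate
11 | (S)-2-methylcyclopent-2-en-1-yl glyoxylate p-toluenesulfonylhydrazone | CC1=CCC[C@@H]1OC(=O)C=NNS(=O)(=O)c1ccc(C)cc1 | intermediate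
12 | (S)-2-methylcyclopent-2-en-1-yl diazoacetate | CC1=CCC[C@@H]1OC(=O)C=[N+]=[N-] | intermediate
13 | 8-methyl-4-oxatricyclo[3.2.1.0(2,8)]octan-3-one, all-cis | O=C1O[C@H]2CC[C@H]3[C@@H]1[C@@]23C | intermediate
14 | 8-methyl-4-oxatricyclo[3.2.1.0(2,8)]octan-3-ol (lactol) | OC1O[C@H]2CC[C@H]3[C@@H]1[C@@]23C | intermediate
15 | 1-methyl-6-endo-[(E)-2-(pinacolboryl)ethenyl]bicyclo[3.1.0]hexan-2-ol, hydroxyl cis to cyclopropane | O[C@H]1CC[C@H]2[C@@H](/C=C/B3OC(C)(C)C(C)(C)O3)[C@@]12C | intermediate
16 | 1-methyl-6-endo-[(E)-2-(pinacolboryl)ethenyl]bicyclo[3.1.0]hexan-2-one | O=C1CC[C@H]2[C@@H](/C=C/B3OC(C)(C)C(C)(C)O3)[C@@]12C | intermediate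
17 | 6-endo-[(E)-2-(4-methoxybenzyloxy)ethenyl]-1-methylbicyclo[3.1.0]hexan-2-one | O=C1CC[C@H]2[C@@H](/C=C/OCc3ccc(OC)cc3)[C@@]12C | intermediate
18 | lithium enolate of 17 | [Li]OC1=CC[C@H]2[C@@H](/C=C/OCc3ccc(OC)cc3)[C@@]12C | intermediate
19 | 3-(dimethylaminomethyl) derivative of 17 (Mannich base) | O=C1C(CN(C)C)C[C@H]2[C@@H](/C=C/OCc3ccc(OC)cc3)[C@@]12C | intermediate
20 | trimethylammoniomethyl ketone iodide | O=C1C(C[N+](C)(C)C)C[C@H]2[C@@H](/C=C/OCc3ccc(OC)cc3)[C@@]12C.[I-] | intermediate
21 | 6-endo-[(E)-2-(4-methoxybenzyloxy)ethenyl]-1-methyl-3-methylidenebicyclo[3.1.0]hexan-2-one | O=C1C(=C)C[C@H]2[C@@H](/C=C/OCc3ccc(OC)cc3)[C@@]12C | intermediate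
22 | union ketone, 3-(lactonylmethyl)-6-endo-[(E)-2-(4-methoxybenzyloxy)ethenyl]-1-methylbicyclo[3.1.0]hexan-2-one | O=C1C(C[C@H]3OC(=O)[C@]4(C)CCC[C@@](C)(O)[C@H]34)C[C@H]2[C@@H](/C=C/OCc5ccc(OC)cc5)[C@@]12C | intermediate
23 | bis(trimethylsilyl) derivative, 2-(trimethylsilyloxy)-6-endo-vinyl-type bicyclo[3.1.0]hex-2-ene | C[Si](C)(C)OC1=C(C[C@H]3OC(=O)[C@]4(C)CCC[C@@](C)(O[Si](C)(C)C)[C@H]34)C[C@H]2[C@@H](/C=C/OCc5ccc(OC)cc5)[C@@]12C | intermediate
24 | rearranged bicyclo[3.2.1]octa-2,6-diene silyl enol ether | CC=1[C@@H]2C=C[C@H](OCc3ccc(OC)cc3)[C@@](C[C@H]4OC(=O)[C@]5(C)CCC[C@@](C)(O[Si](C)(C)C)[C@H]45)(C2)C=1O[Si](C)(C)C | intermediate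
25 | 6-methylidenebicyclo[3.2.1]oct-3-en-7-one with 2-(4-methoxybenzyloxy) group | C=C1[C@@H]2C=C[C@H](OCc3ccc(OC)cc3)[C@@](C[C@H]4OC(=O)[C@]5(C)CCC[C@@](C)(O[Si](C)(C)C)[C@H]45)(C2)C1=O | intermediate
26 | (7R)-7-ol still carrying the tertiary trimethylsilyl ether | C=C1[C@@H]2C=C[C@H](OCc3ccc(OC)cc3)[C@@](C[C@H]4OC(=O)[C@]5(C)CCC[C@@](C)(O[Si](C)(C)C)[C@H]45)(C2)[C@@H]1O | intermediate
27 | (7R)-7-ol with free tertiary alcohol (diol) | C=C1[C@@H]2C=C[C@H](OCc3ccc(OC)cc3)[C@@](C[C@H]4OC(=O)[C@]5(C)CCC[C@@](C)(O)[C@H]45)(C2)[C@@H]1O | intermediate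
28 | (7R)-7-acetate, 2-(4-methoxybenzyl) ether | C=C1[C@@H]2C=C[C@H](OCc3ccc(OC)cc3)[C@@](C[C@H]4OC(=O)[C@]5(C)CCC[C@@](C)(O)[C@H]45)(C2)[C@@H]1OC(C)=O | intermediate
29 | (7R)-7-acetate, 2-ol (allylic alcohol) | C=C1[C@@H]2C=C[C@H](O)[C@@](C[C@H]3OC(=O)[C@]4(C)CCC[C@@](C)(O)[C@H]34)(C2)[C@@H]1OC(C)=O | intermediate
30 | CNP0172716.1 | C=C1[C@@H]2C=CC(=O)[C@@](C[C@H]3OC(=O)[C@]4(C)CCC[C@@](C)(O)[C@H]34)(C2)[C@@H]1OC(C)=O | target

**Step count and risks**

Total: 19 steps. Longest linear sequence: 15 steps (steps 5–19, from 9); the lactone fragment (steps 1–4) joins at step 13.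

Most likely to fail:

- Step 13 (fragment union). The excited iridium complex may oxidise the electron-rich enol ether in competition with the carboxylate, and the exo-methylene ketone may oligomerise, so radical capture could be poor. Fallback, setting out from acid 8: esterify with N-hydroxyphthalimide (N,N'-diisopropylcarbodiimide, 4-dimethylaminopyridine cat.) to the redox-active ester F1. Generate the same lactone radical reductively (Ru(bpy)3(PF6)2, diethyl 2,6-dimethyl-1,4-dihydropyridine-3,5-dicarboxylate, i-Pr2NEt, blue light) in the presence of 21. No strong photo-oxidant is present in this manifold, and the route is rejoined at 22.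

- Step 11 (enol ether formation). Protodeboronation or erosion of the E geometry during the copper-mediated etherification would remove the geometry the rearrangement needs. Fallback, setting out from lactol 14: Takai iodo-olefination (CHI3, CrCl2, THF) to the E-alkenyl iodide alcohol F2; the free hydroxyl cannot cyclise onto an E-alkenyl iodide. Then copper-catalysed C–O coupling with 4-methoxybenzyl alcohol (CuI, 3,4,7,8-tetramethyl-1,10-phenanthroline, Cs2CO3, toluene, 80 °C) to the enol ether alcohol F3, and Dess–Martin oxidation to rejoin the route at 17.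

- Step 3 (tertiary alcohol). Trapping of the planar tertiary radical by O2 may show poor facial selectivity. Fallback, setting out from 6: the concerted, more sterically demanding epoxidation with dimethyldioxirane (acetone, 0 °C) on the convex face to the spiro-epoxide F4. Open it at the CH2 terminus with sodium phenylselenide ((PhSe)2, NaBH4, EtOH) to the β-hydroxy selenide F5, then reductively remove selenium (Bu3SnH, azobisisobutyronitrile, benzene, 80 °C) to rejoin the route at 7.

Further compounds
F1 | step 13 | 1,3-dioxoisoindolin-2-yl (3aS,4R,7aR)-4-hydroxy-4,7a-dimethyl-1-oxooctahydroisobenzofuran-3-carboxylate | O=C(ON1C(=O)c2ccccc2C1=O)C1OC(=O)[C@]2(C)CCC[C@@](C)(O)[C@H]12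
F2 | step 11 | 6-endo-[(E)-2-iodoethenyl]-1-methylbicyclo[3.1.0]hexan-2-ol, hydroxyl cis to cyclopropane | O[C@H]1CC[C@H]2[C@@H](/C=C/I)[C@@]12C
F3 | step 11 | 6-endo-[(E)-2-(4-methoxybenzyloxy)ethenyl]-1-methylbicyclo[3.1.0]hexan-2-ol | O[C@H]1CC[C@H]2[C@@H](/C=C/OCc3ccc(OC)cc3)[C@@]12C
F4 | step 3 | benzyl (7aR)-7a-methyl-1-oxo-spiro[octahydroisobenzofuran-4,2'-oxirane]-3-carboxylate, epoxide oxygen trans to lactone | O=C(OCc1ccccc1)C1OC(=O)[C@]2(C)CCC[C@]3(CO3)[C@H]12
F5 | step 3 | benzyl (3aS,4R,7aR)-4-hydroxy-7a-methyl-1-oxo-4-(phenylselanylmethyl)octahydroisobenzofuran-3-carboxylate | O=C(OCc1ccccc1)C1OC(=O)[C@]2(C)CCC[C@@](C[Se]c3ccccc3)(O)[C@H]12
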